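**Retrosynthetic overview**

- The target is a type B polyprenylated acylphloroglucinol (core C1–C9; cycloheptane carbons C10–C14, joined C6–C10 and C5–C14). Ring B (C1, C8, C7, C6, C5, C9) is closed last, through the C1–C8 bond, by a 1,3-shift of the tertiary carbon C8 from oxygen O9 to carbon C1.
- Enabling feature: a temporary 2,2-dimethyl-dihydropyran (O9, C9, C5, C6, C7, C8) that shares five atoms with ring B. Its C8–O9 bond is a tertiary alkyl vinylogous ester that ionises, and C1 is the enol carbon next to O9. The chair pyran holds C5, C6 and C7 in the target configuration.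
- The pyrano-spirocycle comes from one acid-mediated cascade on a flat, hexasubstituted acylphloroglucinol: ipso-allylation closes the cycloheptane (C5–C6), then O9–C8 closes the pyran.
- The arene comes from C-allyl maclurin and a keto-dienal (reductive alkylation, C5–C14). The keto-dienal comes from (R)-carvone (sets C12) and an allylic phosphonium salt made from but-2-yn-1-ol.
- Ring order: arene ring A (bought) → cycloheptane plus temporary pyran → ring B; then allyl → prenyl cross-metathesis.

Key step: step 13

Remark: 1,3-dicarbonyl units are drawn as one enol tautomer; the isopropenyl group is carried as an acetyl group from step 3 to step 12, because a free isopropenyl group would trap the allyl cation of step 11 in a six-membered ring.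

**Step 1**
Reactants: 1 (R)-carvone
Product: 3 (5S)-2,6,6-trimethyl-5-(prop-1-en-2-yl)cyclohex-2-en-1-one, via 6-methylcarvone 2 (not isolated)
Conditions: LiN(iPr)2, THF, −78 °C, then MeI; repeat LiN(iPr)2, MeI, −78 to 0 °C (one pot)
Reagents that add atoms: iodomethane, CI
Why: Kinetic enolate alkylation at the α′-carbon of the enone, run twice, builds the gem-dimethyl carbon C13, and the isopropenyl-bearing stereocentre (future C12) comes from the chiral pool and is not touched.

**Step 2**
Reactants: 3 (5S)-2,6,6-trimethyl-5-(prop-1-en-2-yl)cyclohex-2-en-1-one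
Product: 4 (5S)-2,6,6-trimethyl-5-(prop-1-en-2-yl)cyclohex-2-en-1-ol (C1 epimers)
Conditions: NaBH4, CeCl3·7H2O, MeOH, 0 °C
Reagents that add atoms: none
Why: Luche reduction gives clean 1,2-reduction of the enone, and the new carbinol centre is destroyed in step 3, so its configuration does not matter.

**Step 3**
Reactants: 4 (5S)-2,6,6-trimethyl-5-(prop-1-en-2-yl)cyclohex-2-en-1-ol
Product: 6 (3R)-3-acetyl-2,2-dimethylpentanedial, via hydroxy-diketo aldehyde 5 (not isolated)
Conditions: O3, CH2Cl2–MeOH, −78 °C; Me2S; then NaIO4, THF–H2O, 0 °C
Reagents that add atoms: ozone, [O-][O+]=O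
Why: Ozonolysis cleaves both alkenes (the isopropenyl group becomes the acetyl mask) and periodate cleavage of the resulting α-hydroxy ketone excises the methyl-bearing ring carbon as acetic acid, all under near-neutral conditions that should not enolise the hindered methine next to the acetyl group.

**Step 4**
Reactants: 7 but-2-yn-1-ol
Product: 9 3-methyl-2-(prop-2-enyl)but-2-en-1-ol, via alkenylmagnesium bromide 8 (not isolated)
Conditions: CH2=CHCH2MgBr (2.5 equiv), Et2O, reflux; then MeI, copper iodide CuI (10 mol %), THF, 0 °C to rt
Reagents that add atoms: allylmagnesium bromide, C=CC[Mg]Br; iodomethane, CI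
Why: Anti-carbomagnesiation of the propargylic alkoxide places the allyl group next to the carbinol carbon and magnesium on the distal carbon (five-membered chelate), and copper-catalysed methylation of that alkenylmagnesium gives the tetrasubstituted alkene, whose two identical methyl groups remove any E/Z issue.

**Step 5**
Reactants: 9 3-methyl-2-(prop-2-enyl)but-2-en-1-ol
Product: 10 4-(bromomethyl)-5-methylhexa-1,4-diene
Conditions: PBr3 (0.4 equiv), pyridine (cat.), Et2O, −10 °C
Reagents that add atoms: phosphorus tribromide, BrP(Br)Br
Why: Standard conversion of a primary allylic alcohol into the bromide by bromide displacement of the phosphite ester.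

**Step 6**
Reactants: 10 4-(bromomethyl)-5-methylhexa-1,4-diene
Product: 11 [3-methyl-2-(prop-2-enyl)but-2-enyl]triphenylphosphonium bromide
Conditions: PPh3, toluene, 60 °C
Reagents that add atoms: triphenylphosphine, c1ccc(cc1)P(c1ccccc1)c1ccccc1
Why: Quaternisation of triphenylphosphine by a primary allylic bromide (nucleophilic substitution) gives the Wittig salt.

**Step 7**
Reactants: 11 [3-methyl-2-(prop-2-enyl)but-2-enyl]triphenylphosphonium bromide; 6 (3R)-3-acetyl-2,2-dimethylpentanedial
Product: 13 (3R)-3-acetyl-2,2,8-trimethyl-7-(prop-2-enyl)nona-5,7-dienal (5E/5Z mixture), via phosphorus ylide 12 (not isolated)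
Conditions: NaN(SiMe3)2 (1.0 equiv), THF, −78 °C; then 6 (1.0 equiv), −78 to −20 °C
Reagents that add atoms: none
Why: Wittig olefination with a semi-stabilised allylic ylide should occur only at the unhindered CH2–CHO and not at the neopentyl aldehyde or the hindered methyl ketone, and the geometry of the new alkene is irrelevant because both isomers give the same allyl cation in step 11.

**Step 8**
Reactants: 14 maclurin
Product: 15 (3,4-dihydroxyphenyl)[2,6-dihydroxy-4-(prop-2-enyloxy)phenyl]methanone
Conditions: allyl bromide (1.0 equiv), K2CO3 (1.0 equiv), acetone, rt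
Reagents that add atoms: allyl bromide, C=CCBr
Why: Williamson etherification with one equivalent of base should select the most acidic, non-chelated para hydroxyl of the phloroglucinol ring, since the two ortho hydroxyls are hydrogen-bonded to the ketone.

**Step 9**
Reactants: 15 (3,4-dihydroxyphenyl)[2,6-dihydroxy-4-(prop-2-enyloxy)phenyl]methanone
Product: 16 (3,4-dihydroxyphenyl)[2,4,6-trihydroxy-3-(prop-2-enyl)phenyl]methanone
Conditions: PhNEt2, 190 °C, sealed tube, argon
Reagents that add atoms: none
Why: Aromatic Claisen rearrangement moves the allyl group to one of the two equivalent free ortho carbons (future C1) and tautomerisation restores the arene.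

**Step 10**
Reactants: 16 (3,4-dihydroxyphenyl)[2,4,6-trihydroxy-3-(prop-2-enyl)phenyl]methanone; 13 (3R)-3-acetyl-2,2,8-trimethyl-7-(prop-2-enyl)nona-5,7-dienal
Product: 18 (3,4-dihydroxyphenyl){3-[(3R)-3-acetyl-2,2,8-trimethyl-7-(prop-2-enyl)nona-5,7-dienyl]-2,4,6-trihydroxy-5-(prop-2-enyl)phenyl}methanone, via o-quinone methide 17 (not isolated)
Conditions: Hantzsch ester (3 equiv), ethylenediammonium diacetate (10 mol %), CH2Cl2–MeOH, 0 °C to rt
Reagents that add atoms: none
Why: Knoevenagel-type condensation of the only free arene carbon (future C5) with the neopentyl aldehyde gives an o-quinone methide that is reduced in situ by hydride transfer from the Hantzsch ester (three-component reductive alkylation), forming the C5–C14 bond without creating a stereocentre or reducing the ketones or the diene.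

**Step 11**
Reactants: 18 hexasubstituted acylphloroglucinol (as named in step 10)
Product: 20 acetyl pyrano-spirocycle (chair pyran on O9 with C10 and the 7-allyl group equatorial and trans, C14 axial; 12-acetyl on the cycloheptane face opposite the pyran), via spiro-dienone 19 (not isolated)
Conditions: camphorsulfonic acid (10 mol %), CH2Cl2–(CF3)2CHOH 9:1, 2 mM, 0 °C to rt
Reagents that add atoms: none
Why: Proposed new method: protonation of the conjugated diene at its terminus gives a 1,1-dimethylallyl cation that is attacked at its secondary end by the fully substituted arene carbon C5 (ipso Friedel–Crafts dearomatisation closing the cycloheptane), and the new tetrasubstituted alkene is then protonated and captured by the non-chelated enol oxygen O9 to close the pyran — the closest known types are acid-mediated chroman annulation of phenols with 1,3-dienes and dearomative C-prenylation of acylphloroglucinols — and because both bond formations are reversible the product should settle as the chair pyran that keeps the hydrogen-bonded triketone intact, which fixes C5, C6 and C7 relative to one another, whereas the preference for the shown sense relative to the existing C12 centre rests only on a pseudo-equatorial acetyl group and is the weak point.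

**Step 12**
Reactants: 20 acetyl pyrano-spirocycle
Product: 21 isopropenyl pyrano-spirocycle
Conditions: Ph3PCH3Br (6 equiv), KOtBu (8 equiv), THF, 0 to 40 °C
Reagents that add atoms: methyltriphenylphosphonium bromide, C[P+](c1ccccc1)(c1ccccc1)c1ccccc1.[Br-]
Why: Wittig methylenation of the hindered methyl ketone unmasks the isopropenyl group, the triketone enolate and phenoxides formed first being inert to the ylide, and enolisation should occur at the methyl group rather than at the hindered C12 methine, so C12 should keep its configuration.

**Step 13**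
Reactants: 21 isopropenyl pyrano-spirocycle
Product: 24 1,7-diallyl bicyclo[3.3.1]nonane trione (7-allyl endo, C6–C10 bond trans to it, cycloheptane cis-fused), via silylated pyran 22 (not isolated), via silylated trione 23 (not isolated)
Conditions: Me3SiOTf (3.5 equiv), 2,6-di-tert-butyl-4-methylpyridine (3.2 equiv), CH2Cl2, −78 to −20 °C; then aq NaHCO3–MeOH, 0 °C
Reagents that add atoms: none
Why: Proposed new method: silylation of the three hydroxyls gives a silyl dienol ether, Me3SiOTf then activates the vinylogous ester so that the tertiary C8–O9 bond ionises, and the C8 cation, held above ring A by the C6–C7 tether, recombines with the enol carbon C1 next to C9 instead of with O9, a 1,3-shift of C8 from oxygen to carbon. The closest known reaction types are Lewis-acid-mediated 1,3-O-to-C rearrangements of enol ethers (Petasis–Ferrier type), α-tert-alkylation of silyl enol ethers by tertiary cations, and the formic-acid cationic closure of lavandulyl-type side chains onto dearomatised acylphloroglucinols. Ring B (C1, C8, C7, C6, C5, C9) is closed by the C1–C8 bond in a 6-exo-type cation capture through a boat-like transition state that keeps C10 and the 7-allyl group pseudo-equatorial as they were in the chair pyran, while the temporary pyran is destroyed. C1 is the only new stereocentre and is dictated by the tether, since C8 can reach only the enol face on which C6 stands; C5, C6 and C7 are untouched because no Brønsted acid is present to re-ionise the C5–C6 bond or epimerise C7. The step needs C- over O-alkylation and C1 over C3: return to O9 only regenerates the enol ether while C–C bond formation is irreversible, C3 is blocked by the aroyl group, and the hindered pyridine removes triflic acid so that the isopropenyl and allyl groups are not protonated.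

**Step 14**
Reactants: 24 1,7-diallyl bicyclo[3.3.1]nonane trione
Product: 25 target CNP0140614.2
Conditions: second-generation Grubbs catalyst (10 mol %), 2-methylbut-2-ene (co-solvent), CH2Cl2, 40 °C
Reagents that add atoms: 2-methylbut-2-ene, CC=C(C)C
Why: Olefin cross-metathesis with excess 2-methylbut-2-ene converts both monosubstituted allyl groups into prenyl groups, while the 1,1-disubstituted isopropenyl group is a poor metathesis partner and no stereocentre is affected.

**Compound list**

1 | (R)-carvone | CC1=CC[C@H](CC1=O)C(C)=C | starting material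
2 | (5R)-6-methylcarvone (C6 epimers) | CC1=CC[C@H](C(C)C1=O)C(C)=C | intermediate
3 | (5S)-2,6,6-trimethyl-5-(prop-1-en-2-yl)cyclohex-2-en-1-one | CC1=CC[C@H](C(C)(C)C1=O)C(C)=C | intermediate
4 | (5S)-2,6,6-trimethyl-5-(prop-1-en-2-yl)cyclohex-2-en-1-ol (C1 epimers) | CC1=CC[C@H](C(C)(C)C1O)C(C)=C | intermediate
5 | (3R)-3-acetyl-5-hydroxy-4,4-dimethyl-6-oxoheptanal (C5 epimers) | O=CC[C@H](C(C)(C)C(O)C(C)=O)C(C)=O | intermediate
6 | (3R)-3-acetyl-2,2-dimethylpentanedial | O=CC[C@H](C(C)(C)C=O)C(C)=O | intermediate
7 | but-2-yn-1-ol | CC#CCO | starting material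
8 | chelated alkenylmagnesium bromide from allyl addition | C=CCC(CO[Mg]Br)=C(C)[Mg]Br | intermediate
9 | 3-methyl-2-(prop-2-enyl)but-2-en-1-ol | C=CCC(CO)=C(C)C | intermediate
10 | 4-(bromomethyl)-5-methylhexa-1,4-diene | C=CCC(CBr)=C(C)C | intermediate
11 | [3-methyl-2-(prop-2-enyl)but-2-enyl]triphenylphosphonium bromide | C=CCC(C[P+](c1ccccc1)(c1ccccc1)c1ccccc1)=C(C)C.[Br-] | intermediate
12 | allylic phosphorus ylide of 11 | C=CCC(C=P(c1ccccc1)(c1ccccc1)c1ccccc1)=C(C)C | intermediate
13 | (3R)-3-acetyl-2,2,8-trimethyl-7-(prop-2-enyl)nona-5,7-dienal (5E/5Z mixture) | C=CCC(=C(C)C)C=CC[C@H](C(C)(C)C=O)C(C)=O | intermediate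
14 | maclurin, (3,4-dihydroxyphenyl)(2,4,6-trihydroxyphenyl)methanone | O=C(c1ccc(O)c(O)c1)c1c(O)cc(O)cc1O | starting material
15 | (3,4-dihydroxyphenyl)[2,6-dihydroxy-4-(prop-2-enyloxy)phenyl]methanone | O=C(c1ccc(O)c(O)c1)c1c(O)cc(OCC=C)cc1O | intermediate
16 | (3,4-dihydroxyphenyl)[2,4,6-trihydroxy-3-(prop-2-enyl)phenyl]methanone | O=C(c1ccc(O)c(O)c1)c1c(O)c(CC=C)c(O)cc1O | intermediate
17 | o-quinone methide from 16 and 13 (exocyclic C5=C14) | O=C(c1ccc(O)c(O)c1)C1=C(O)C(CC=C)=C(O)C(=CC(C)(C)[C@@H](CC=CC(CC=C)=C(C)C)C(C)=O)C1=O | intermediate
18 | (3,4-dihydroxyphenyl){3-[(3R)-3-acetyl-2,2,8-trimethyl-7-(prop-2-enyl)nona-5,7-dienyl]-2,4,6-trihydroxy-5-(prop-2-enyl)phenyl}methanone | O=C(c1ccc(O)c(O)c1)c1c(O)c(CC=C)c(O)c(CC(C)(C)[C@@H](CC=CC(CC=C)=C(C)C)C(C)=O)c1O | intermediate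
19 | spiro-dienone: cycloheptane spiro-fused at C5, C6 bearing the 2-allyl-3-methylbut-2-en-2-yl group (productive diastereomer shown) | CC(=O)[C@@H]1CC[C@@H](C(CC=C)=C(C)C)[C@@]2(CC1(C)C)C(O)=C(C(=O)c3ccc(O)c(O)c3)C(=O)C(CC=C)=C2O | intermediate
20 | acetyl pyrano-spirocycle: chair 2,2-dimethyl-dihydropyran (O9, C8, C7, C6, C5, C9), C10 and 7-allyl equatorial and trans, C14 axial, 12-acetyl on the face opposite the pyran | CC(=O)[C@@H]1CC[C@H]2[C@H](CC=C)C(C)(C)OC3=C(CC=C)C(=O)C(C(=O)c4ccc(O)c(O)c4)=C(O)[C@@]32CC1(C)C | intermediate
21 | isopropenyl pyrano-spirocycle (as 20, isopropenyl at C12) | C=C(C)[C@@H]1CC[C@H]2[C@H](CC=C)C(C)(C)OC3=C(CC=C)C(=O)C(C(=O)c4ccc(O)c(O)c4)=C(O)[C@@]32CC1(C)C | intermediate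
22 | tris(trimethylsilyl) ether of 21 | C=C(C)[C@@H]1CC[C@H]2[C@H](CC=C)C(C)(C)OC3=C(CC=C)C(=O)C(C(=O)c4ccc(O[Si](C)(C)C)c(O[Si](C)(C)C)c4)=C(O[Si](C)(C)C)[C@@]32CC1(C)C | intermediate
23 | tris(trimethylsilyl) ether of 24 | C=C(C)[C@@H]1CC[C@H]2[C@H](CC=C)C(C)(C)[C@]3(CC=C)C(=O)C(C(=O)c4ccc(O[Si](C)(C)C)c(O[Si](C)(C)C)c4)=C(O[Si](C)(C)C)[C@@]2(CC1(C)C)C3=O | intermediate
24 | 1,7-diallyl bicyclo[3.3.1]nonane-2,4,9-trione: 7-allyl endo, C6–C10 trans to it, cycloheptane cis-fused at C5–C6, 12-isopropenyl on the face opposite C7 and C9 | C=C(C)[C@@H]1CC[C@H]2[C@H](CC=C)C(C)(C)[C@]3(CC=C)C(=O)C(C(=O)c4ccc(O)c(O)c4)=C(O)[C@@]2(CC1(C)C)C3=O | intermediate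
25 | CNP0140614.2 (as 24 with prenyl groups at C1 and C7) | C=C(C)[C@@H]1CC[C@H]2[C@H](CC=C(C)C)C(C)(C)[C@]3(CC=C(C)C)C(=O)C(C(=O)c4ccc(O)c(O)c4)=C(O)[C@@]2(CC1(C)C)C3=O | target

**Step count**

Total steps: 14. Longest linear sequence: 9 steps (steps 1, 2, 3, 7, 10, 11, 12, 13, 14).

**Three steps most likely to fail**

Step 11 (proposed new method). The pyran may close on the chelated oxygen O4 instead of O9. The new C5/C6/C7 triad may form with little preference relative to the remote C12 centre. Slow enolisation of the acetyl group may erode C12, and direct C-alkylation at C1 may occur before the pyran template has equilibrated. The fallback sets out from 18 and returns at 20. Zerovalent-palladium-catalysed hydroalkylation of the 1,3-diene [Pd2(dba)3, a chiral phosphinooxazoline ligand, catalytic acid co-catalyst], a known reaction type for 1,3-dicarbonyl C–H acids, forms the C5–C6 bond through a π-allyl complex under ligand control and gives the spiro-dienone 19, this time isolated. Catalytic pyridinium p-toluenesulfonate in toluene then closes the pyran on O9 (acid-catalysed cyclo-etherification of a C-prenyl-type enol) to give 20. This fallback makes no compound outside the compound list (F0).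

Step 13 (proposed new method). The ion pair may simply return to oxygen, or lose a proton to give a ring-opened alkene, faster than the boat-like C1–C8 bond can form. The fallback sets out from 21 and returns at 24. Me3SiOTf with excess triethylamine opens the pyran by elimination to the ring-opened seco-triene F1, which carries the isopropenyl/allyl side chain on C6 and the free enol at C9. F1 is then stirred in neat formic acid at room temperature, the established Brønsted-acid cationic cyclisation of such side chains onto the alkyl-bearing enol carbon, to give 24. The reaction time must be kept short, because the C12 isopropenyl group and the C5–C6 bond are exposed to acid.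

Step 10. The o-quinone methide may be consumed by intramolecular hetero-Diels–Alder reaction with the tethered diene (domino Knoevenagel/cycloaddition) before hydride transfer can reduce it. The fallback sets out from 6 and 16 and returns at 18. Selective acetalisation of the unhindered aldehyde of 6 [CH(OMe)3, MeOH, pyridinium p-toluenesulfonate, 0 °C] gives (3R)-3-acetyl-5,5-dimethoxy-2,2-dimethylpentanal F2. The same reductive alkylation of 16 with F2, now with no alkene within reach of the quinone methide, gives the arene acetal F3. Aqueous acetic acid frees the arene aldehyde F4. After silylation of the phenols in the flask with N,O-bis(trimethylsilyl)acetamide, Wittig olefination of F4 with ylide 12 gives 18.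

**Further compounds**

F0 | step 11 | none | none
F1 | step 13 | ring-opened seco-triene: spiro-dienone with free C9 enol, C6 bearing the (S)-configured CH(allyl)(isopropenyl) carbon C7 | C=C(C)[C@@H]1CC[C@@H]([C@H](CC=C)C(C)=C)[C@@]2(CC1(C)C)C(O)=C(C(=O)c3ccc(O)c(O)c3)C(=O)C(CC=C)=C2O
F2 | step 10 | (3R)-3-acetyl-5,5-dimethoxy-2,2-dimethylpentanal | COC(OC)C[C@H](C(C)(C)C=O)C(C)=O
F3 | step 10 | (3,4-dihydroxyphenyl){3-[(3R)-3-acetyl-5,5-dimethoxy-2,2-dimethylpentyl]-2,4,6-trihydroxy-5-(prop-2-enyl)phenyl}methanone | O=C(c1ccc(O)c(O)c1)c1c(O)c(CC=C)c(O)c(CC(C)(C)[C@@H](CC(OC)OC)C(C)=O)c1O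
F4 | step 10 | (3,4-dihydroxyphenyl){3-[(3R)-3-acetyl-2,2-dimethyl-5-oxopentyl]-2,4,6-trihydroxy-5-(prop-2-enyl)phenyl}methanone | O=C(c1ccc(O)c(O)c1)c1c(O)c(CC=C)c(O)c(CC(C)(C)[C@@H](CC=O)C(C)=O)c1O
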